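**Plan**
Retrosynthesis: (1) the C2'–C3' bond between the side-chain methine and the (E)-alkene is cut to a C2' secondary bromide on the intact 1,2-dioxane and a terminal enyne; (2) C6–C1' is cut to a cyclic peroxyketal (peroxycarbenium allylation); (3) the ring O2–C3 bond (invertive SN2) and the C6 peroxyketal (ozonolysis in methanol) are cut to an acyclic anti mesylate; (4) that chain goes back to a Sharpless epoxy alcohol.
Forward: the C1–C6 chain is built first, the single ring (the 1,2-dioxane) is closed by 6-exo-tet O-alkylation, an allyl group is placed on C6, the phenyl-diene arm is joined last, then desilylation and oxidation give the acid.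
Stereochemistry: C3/C4 from Sharpless epoxidation and invertive cuprate opening, with a further inversion at C3 on ring closure; C6 from axial attack on the peroxycarbenium ion; C6' from an Evans alkylation; C2' and the (E)-C3'=C4' geometry from the key step.
Enabling feature: C2' is a methyl-bearing secondary carbon between the C1' methylene on quaternary C6 of the dioxane ring and the C3'=C4' alkene. As a radical it is planar, so both C2' epimers of the bromide can be funnelled by a chiral nickel catalyst into one configuration while an alkyne-derived (E)-alkenyl group is delivered. It lies γ to ring oxygen O1, the position least prone to attack on the O–O bond.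

Key step: step 17

Remark: locants follow the target throughout (ring O1, O2, C3 with the two-carbon arm, C4-Me, C5, C6 with Me and the side chain C1'–C8'); compounds 1 and 16 are taken as purchasable.

Step 1
Reactants: 1 tert-butyl(but-3-yn-1-yloxy)dimethylsilane
Product: 3 5-[(tert-butyldimethylsilyl)oxy]pent-2-yn-1-ol, via lithium acetylide 2 (not isolated)
Conditions: n-BuLi, THF, –78 °C; (CH2O)n, –78 °C → rt; H2O
Reagents that add atoms: paraformaldehyde (reacts as formaldehyde), C=O
Why: Deprotonation of the terminal alkyne and 1,2-addition of the acetylide to formaldehyde (aldehyde alkynylation) is a standard hydroxymethylation that forms no stereocentre.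

Step 2
Reactants: 3 5-[(tert-butyldimethylsilyl)oxy]pent-2-yn-1-ol
Product: 4 (2E)-5-[(tert-butyldimethylsilyl)oxy]pent-2-en-1-ol
Conditions: NaAlH2(OCH2CH2OMe)2, THF, 0 °C; H2O
Reagents that add atoms: none
Why: Alkoxide-directed trans-hydroalumination of a propargylic alcohol should give the (E)-allylic alcohol only.

Step 3
Reactants: 4 (2E)-5-[(tert-butyldimethylsilyl)oxy]pent-2-en-1-ol
Product: 5 [(2R,3R)-3-{2-[(tert-butyldimethylsilyl)oxy]ethyl}oxiran-2-yl]methanol
Conditions: Ti(OiPr)4 (cat.), D-(–)-diethyl tartrate (cat.), t-BuOOH, 4 Å MS, CH2Cl2, –20 °C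
Reagents that add atoms: tert-butyl hydroperoxide, CC(C)(C)OO
Why: Sharpless asymmetric epoxidation, in which the D-(–)-tartrate ligand directs oxygen to the face of the (E)-allylic alcohol that gives the (2R,3R)-epoxide, fixing the later C3 oxygen centre and the carbon that becomes C4.

Step 4
Reactants: 5 [(2R,3R)-3-{2-[(tert-butyldimethylsilyl)oxy]ethyl}oxiran-2-yl]methanol
Product: 6 (2S,3R)-5-[(tert-butyldimethylsilyl)oxy]-2-methylpentane-1,3-diol
Conditions: Me2CuLi (made in the flask from MeLi and CuI), Et2O, –40 → –20 °C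
Reagents that add atoms: lithium dimethylcuprate, [Li+].C[Cu-]C
Why: Hydroxyl-directed SN2 opening of the 2,3-epoxy alcohol by the cuprate at the carbon next to CH2OH, with inversion, should turn the trans-epoxide into the anti 2-methyl-1,3-diol, which sets C4 as (S) and leaves the C3–O centre as (R).

Step 5
Reactants: 6 (2S,3R)-5-[(tert-butyldimethylsilyl)oxy]-2-methylpentane-1,3-diol
Product: 7 (2S,3R)-5-[(tert-butyldimethylsilyl)oxy]-3-hydroxy-2-methylpentyl 4-methylbenzenesulfonate
Conditions: TsCl, Et3N, Bu2SnO (cat.), CH2Cl2, 0 °C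
Reagents that add atoms: 4-methylbenzenesulfonyl chloride, Cc1ccc(cc1)S(Cl)(=O)=O
Why: Tin-catalysed sulfonylation should select the primary over the secondary hydroxyl without touching either stereocentre.

Step 6
Reactants: 7 (2S,3R)-5-[(tert-butyldimethylsilyl)oxy]-3-hydroxy-2-methylpentyl 4-methylbenzenesulfonate
Product: 8 (3R,4S)-1-[(tert-butyldimethylsilyl)oxy]-4,6-dimethylhept-6-en-3-ol
Conditions: CH2=C(CH3)MgBr (excess), CuI (cat.), THF, –30 → 0 °C
Reagents that add atoms: isopropenylmagnesium bromide, C=C(C)[Mg]Br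
Why: Copper-catalysed Grignard cross-coupling at the primary tosylate installs the isopropenyl group (C6 and its methyl), the magnesium alkoxide being too poor a nucleophile at this temperature to close an oxetane, and no stereocentre is involved.

Step 7
Reactants: 8 (3R,4S)-1-[(tert-butyldimethylsilyl)oxy]-4,6-dimethylhept-6-en-3-ol
Product: 9 (3R,4S)-1-[(tert-butyldimethylsilyl)oxy]-4,6-dimethylhept-6-en-3-yl methanesulfonate
Conditions: MsCl, Et3N, CH2Cl2, 0 °C
Reagents that add atoms: methanesulfonyl chloride, CS(Cl)(=O)=O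
Why: Standard mesylation with retention at C3 prepares the anti C3/C4 leaving group for the invertive ring closure.

Step 8
Reactants: 9 (3R,4S)-1-[(tert-butyldimethylsilyl)oxy]-4,6-dimethylhept-6-en-3-yl methanesulfonate
Product: 10 (3R,4S)-1-[(tert-butyldimethylsilyl)oxy]-6-hydroperoxy-6-methoxy-4-methylheptan-3-yl methanesulfonate (both C6 epimers)
Conditions: O3, MeOH/CH2Cl2, –78 °C; N2 purge, no reductant
Reagents that add atoms: ozone, [O-][O+]=O; methanol, CO
Why: Criegee ozonolysis of the 1,1-disubstituted alkene in methanol should give the ketone carbonyl oxide, which methanol traps as the α-methoxy hydroperoxide, C6 arising as a mixture that is erased in step 10.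

Step 9
Reactants: 10 (3R,4S)-1-[(tert-butyldimethylsilyl)oxy]-6-hydroperoxy-6-methoxy-4-methylheptan-3-yl methanesulfonate
Product: 11 (3S,4S)-3-{2-[(tert-butyldimethylsilyl)oxy]ethyl}-6-methoxy-4,6-dimethyl-1,2-dioxane (both C6 epimers)
Conditions: KOtBu, 18-crown-6, THF, 0 °C
Reagents that add atoms: none
Why: Intramolecular 6-exo-tet SN2 alkylation of the hydroperoxide anion (a strong nucleophile but weak base) by the secondary mesylate closes the 1,2-dioxane with inversion at C3, converting the anti C3/C4 pair into the 3,4-cis arrangement of the target.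

Step 10
Reactants: 11 (3S,4S)-3-{2-[(tert-butyldimethylsilyl)oxy]ethyl}-6-methoxy-4,6-dimethyl-1,2-dioxane
Product: 12 (3S,4S,6S)-6-allyl-3-{2-[(tert-butyldimethylsilyl)oxy]ethyl}-4,6-dimethyl-1,2-dioxane
Conditions: CH2=CHCH2SiMe3, TMSOTf (cat.), CH2Cl2, –78 °C
Reagents that add atoms: allyltrimethylsilane, C=CC[Si](C)(C)C
Why: Lewis-acid ionisation of the peroxyketal to the cyclic peroxycarbenium ion and Hosomi–Sakurai allylation, in which axial attack on the half-chair with the C4 methyl pseudo-equatorial and the C3 arm pseudo-axial on the far face should place the allyl group trans to both and so set C6.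

Step 11
Reactants: 12 (3S,4S,6S)-6-allyl-3-{2-[(tert-butyldimethylsilyl)oxy]ethyl}-4,6-dimethyl-1,2-dioxane
Product: 14 (3S,4S,6R)-3-{2-[(tert-butyldimethylsilyl)oxy]ethyl}-6-(2-hydroxypropyl)-4,6-dimethyl-1,2-dioxane (both C2' epimers), via organomercury acetate 13 (not isolated)
Conditions: Hg(OAc)2, THF/H2O, 0 °C; NaBH4, aq. NaOH, 0 °C
Reagents that add atoms: water, O
Why: Markovnikov oxymercuration of the terminal alkene followed by reductive demercuration gives the secondary alcohol, and the C2' mixture is acceptable because step 17 is stereoconvergent.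

Step 12
Reactants: 14 (3S,4S,6R)-3-{2-[(tert-butyldimethylsilyl)oxy]ethyl}-6-(2-hydroxypropyl)-4,6-dimethyl-1,2-dioxane
Product: 15 (3S,4S,6R)-6-(2-bromopropyl)-3-{2-[(tert-butyldimethylsilyl)oxy]ethyl}-4,6-dimethyl-1,2-dioxane (both C2' epimers)
Conditions: CBr4, PPh3, CH2Cl2, 0 °C
Reagents that add atoms: tetrabromomethane, BrC(Br)(Br)Br
Why: Appel bromination through the alkoxyphosphonium ion, in which the phosphine should be consumed by CBr4 faster than it can attack the hindered O–O bond, with C2' remaining a mixture.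

Step 13
Reactants: 16 (4R)-4-benzyl-3-propanoyl-1,3-oxazolidin-2-one
Product: 18 (4R)-4-benzyl-3-[(2S)-2-methylpent-4-ynoyl]-1,3-oxazolidin-2-one, via sodium enolate 17 (not isolated)
Conditions: NaN(SiMe3)2, THF, –78 °C; HC≡CCH2Br, –78 → –40 °C
Reagents that add atoms: 3-bromoprop-1-yne, C#CCBr
Why: Evans asymmetric alkylation, in which the chelated (Z)-enolate is alkylated on the face away from the benzyl group to set the (2S) centre that becomes C6'.

Step 14
Reactants: 18 (4R)-4-benzyl-3-[(2S)-2-methylpent-4-ynoyl]-1,3-oxazolidin-2-one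
Product: 19 (2S)-2-methylpent-4-yn-1-ol
Conditions: LiBH4, MeOH, Et2O, 0 °C
Reagents that add atoms: none
Why: Reductive cleavage of the imide by borohydride releases the primary alcohol without epimerisation and returns the auxiliary.

Step 15
Reactants: 19 (2S)-2-methylpent-4-yn-1-ol
Product: 20 (2S)-2-methylpent-4-ynal
Conditions: Dess–Martin periodinane, NaHCO3, CH2Cl2, 0 °C; used without purification
Reagents that add atoms: none
Why: Buffered Dess–Martin oxidation is non-epimerising, and the volatile aldehyde is carried on directly.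

Step 16
Reactants: 20 (2S)-2-methylpent-4-ynal
Product: 21 [(1E,3S)-3-methylhex-1-en-5-yn-1-yl]benzene
Conditions: (EtO)2P(O)CH2Ph, NaN(SiMe3)2, THF, –78 °C; then 20, –78 °C → rt
Reagents that add atoms: diethyl benzylphosphonate, CCOP(=O)(OCC)Cc1ccccc1
Why: Horner–Wadsworth–Emmons olefination with the benzylphosphonate anion should give the (E)-styrene, and adding the aldehyde to the preformed anion at low temperature limits α-epimerisation.

Step 17
Reactants: 15 (3S,4S,6R)-6-(2-bromopropyl)-3-{2-[(tert-butyldimethylsilyl)oxy]ethyl}-4,6-dimethyl-1,2-dioxane (both C2' epimers); 21 [(1E,3S)-3-methylhex-1-en-5-yn-1-yl]benzene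
Product: 24 (3S,4S,6S)-3-{2-[(tert-butyldimethylsilyl)oxy]ethyl}-4,6-dimethyl-6-[(2R,3E,6S,7E)-2,6-dimethyl-8-phenylocta-3,7-dien-1-yl]-1,2-dioxane, via alkenylzirconocene chloride 22 (not isolated), via alkenylzinc chloride 23 (not isolated)
Conditions: 21, Cp2Zr(H)Cl, THF, rt; ZnCl2, 0 °C; then 15, NiCl2·glyme (cat.), i-Pr-PyBox (cat.; the enantiomer that delivers the drawn C2' configuration), DMA/THF, 0 °C → rt
Reagents that add atoms: none
Why: Proposed new method: syn-hydrozirconation of the alkyne of 21 fixes the (E)-C3'=C4' geometry, Zr-to-Zn exchange gives 23, and in the nickel cycle a monovalent nickel species abstracts bromine from either C2' epimer of 15 so that both collapse to one planar secondary radical, which is captured by the chiral alkenyl–nickel–PyBox complex and leaves by C(sp3)–C(sp2) reductive elimination from trivalent nickel. The closest known reaction types are the nickel-catalysed stereoconvergent Negishi alkenylations and arylations of racemic secondary alkyl halides (activated by a carbonyl, nitrile, sulfonyl or aryl group, or unactivated but carrying a remote coordinating oxygen) and the non-selective nickel–PyBox Negishi coupling of unactivated secondary bromides; what is new is ligand-controlled convergence at an unactivated methyl carbinyl radical with an alkenylzinc partner. No ring is closed. The one new stereocentre, C2', is controlled by the ligand at the radical-capture and reductive-elimination stage, and the (E)-alkene by the syn-hydrozirconation; C3, C4, C6 and C6' are remote and untouched. The step needs discrimination between the two faces of a radical flanked by a methyl group and by the CH2–C6 arm, which the substrate helps through the large size difference between these groups (C6 is quaternary) and through ring oxygens O1 and O2, which can reach nickel in five- and six-membered chelates as the directing oxygens of the known unactivated cases do. It also needs the O–O bond, the styrene and the silyl ether to survive, which the base-free conditions and the position of the radical γ to O1 (slow four-membered attack on the peroxide) should secure.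

Step 18
Reactants: 24 (3S,4S,6S)-3-{2-[(tert-butyldimethylsilyl)oxy]ethyl}-4,6-dimethyl-6-[(2R,3E,6S,7E)-2,6-dimethyl-8-phenylocta-3,7-dien-1-yl]-1,2-dioxane
Product: 25 2-[(3S,4S,6S)-4,6-dimethyl-6-[(2R,3E,6S,7E)-2,6-dimethyl-8-phenylocta-3,7-dien-1-yl]-1,2-dioxan-3-yl]ethanol
Conditions: HF·pyridine, pyridine/THF, 0 °C → rt
Reagents that add atoms: none
Why: Buffered fluoride cleavage of the primary silyl ether avoids the basic conditions that could start Kornblum–DeLaMare cleavage of the peroxide at C3–H.

Step 19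
Reactants: 25 2-[(3S,4S,6S)-4,6-dimethyl-6-[(2R,3E,6S,7E)-2,6-dimethyl-8-phenylocta-3,7-dien-1-yl]-1,2-dioxan-3-yl]ethanol
Product: 26 2-[(3S,4S,6S)-4,6-dimethyl-6-[(2R,3E,6S,7E)-2,6-dimethyl-8-phenylocta-3,7-dien-1-yl]-1,2-dioxan-3-yl]acetic acid
Conditions: TEMPO (cat.), PhI(OAc)2, MeCN/H2O, rt
Reagents that add atoms: water, O
Why: Oxoammonium (TEMPO/PhI(OAc)2) oxidation of the primary alcohol through the aldehyde hydrate to the carboxylic acid should leave both alkenes and the O–O bond untouched.

**Compound list**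
1 | tert-butyl(but-3-yn-1-yloxy)dimethylsilane | C#CCCO[Si](C)(C)C(C)(C)C | starting material
2 | lithium 4-[(tert-butyldimethylsilyl)oxy]but-1-yn-1-ide | [Li]C#CCCO[Si](C)(C)C(C)(C)C | intermediate
3 | 5-[(tert-butyldimethylsilyl)oxy]pent-2-yn-1-ol | OCC#CCCO[Si](C)(C)C(C)(C)C | intermediate
4 | (2E)-5-[(tert-butyldimethylsilyl)oxy]pent-2-en-1-ol | OC/C=C/CCO[Si](C)(C)C(C)(C)C | intermediate
5 | [(2R,3R)-3-{2-[(tert-butyldimethylsilyl)oxy]ethyl}oxiran-2-yl]methanol | OC[C@H]1O[C@@H]1CCO[Si](C)(C)C(C)(C)C | intermediate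
6 | (2S,3R)-5-[(tert-butyldimethylsilyl)oxy]-2-methylpentane-1,3-diol | OC[C@H](C)[C@H](O)CCO[Si](C)(C)C(C)(C)C | intermediate
7 | (2S,3R)-5-[(tert-butyldimethylsilyl)oxy]-3-hydroxy-2-methylpentyl 4-methylbenzenesulfonate | Cc1ccc(cc1)S(=O)(=O)OC[C@H](C)[C@H](O)CCO[Si](C)(C)C(C)(C)C | intermediate
8 | (3R,4S)-1-[(tert-butyldimethylsilyl)oxy]-4,6-dimethylhept-6-en-3-ol | C=C(C)C[C@H](C)[C@H](O)CCO[Si](C)(C)C(C)(C)C | intermediate
9 | (3R,4S)-1-[(tert-butyldimethylsilyl)oxy]-4,6-dimethylhept-6-en-3-yl methanesulfonate | C=C(C)C[C@H](C)[C@H](OS(C)(=O)=O)CCO[Si](C)(C)C(C)(C)C | intermediate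
10 | (3R,4S)-1-[(tert-butyldimethylsilyl)oxy]-6-hydroperoxy-6-methoxy-4-methylheptan-3-yl methanesulfonate (both C6 epimers, C6 left open) | COC(C)(OO)C[C@H](C)[C@H](OS(C)(=O)=O)CCO[Si](C)(C)C(C)(C)C | intermediate
11 | (3S,4S)-3-{2-[(tert-butyldimethylsilyl)oxy]ethyl}-6-methoxy-4,6-dimethyl-1,2-dioxane (both C6 epimers, C6 left open) | COC1(C)C[C@H](C)[C@H](CCO[Si](C)(C)C(C)(C)C)OO1 | intermediate
12 | (3S,4S,6S)-6-allyl-3-{2-[(tert-butyldimethylsilyl)oxy]ethyl}-4,6-dimethyl-1,2-dioxane | C=CC[C@@]1(C)C[C@H](C)[C@H](CCO[Si](C)(C)C(C)(C)C)OO1 | intermediate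
13 | (3S,4S,6R)-6-[3-(acetoxymercurio)-2-hydroxypropyl]-3-{2-[(tert-butyldimethylsilyl)oxy]ethyl}-4,6-dimethyl-1,2-dioxane (C2' left open) | CC(=O)O[Hg]CC(O)C[C@@]1(C)C[C@H](C)[C@H](CCO[Si](C)(C)C(C)(C)C)OO1 | intermediate
14 | (3S,4S,6R)-3-{2-[(tert-butyldimethylsilyl)oxy]ethyl}-6-(2-hydroxypropyl)-4,6-dimethyl-1,2-dioxane (both C2' epimers, C2' left open) | CC(O)C[C@@]1(C)C[C@H](C)[C@H](CCO[Si](C)(C)C(C)(C)C)OO1 | intermediate
15 | (3S,4S,6R)-6-(2-bromopropyl)-3-{2-[(tert-butyldimethylsilyl)oxy]ethyl}-4,6-dimethyl-1,2-dioxane (both C2' epimers, C2' left open) | CC(Br)C[C@@]1(C)C[C@H](C)[C@H](CCO[Si](C)(C)C(C)(C)C)OO1 | intermediate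
16 | (4R)-4-benzyl-3-propanoyl-1,3-oxazolidin-2-one | CCC(=O)N1[C@H](Cc2ccccc2)COC1=O | starting material
17 | sodium (Z)-enolate of 16 | [Na+].C/C=C(\[O-])N1[C@H](Cc2ccccc2)COC1=O | intermediate
18 | (4R)-4-benzyl-3-[(2S)-2-methylpent-4-ynoyl]-1,3-oxazolidin-2-one | C#CC[C@H](C)C(=O)N1[C@H](Cc2ccccc2)COC1=O | intermediate
19 | (2S)-2-methylpent-4-yn-1-ol | C#CC[C@H](C)CO | intermediate
20 | (2S)-2-methylpent-4-ynal | C#CC[C@H](C)C=O | intermediate
21 | [(1E,3S)-3-methylhex-1-en-5-yn-1-yl]benzene | C#CC[C@H](C)/C=C/c1ccccc1 | intermediate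
22 | chlorobis(cyclopentadienyl)[(1E,4S,5E)-4-methyl-6-phenylhexa-1,5-dien-1-yl]zirconium | C[C@H](/C=C/c1ccccc1)C/C=C/[Zr](Cl)(C1C=CC=C1)C1C=CC=C1 | intermediate
23 | chloro[(1E,4S,5E)-4-methyl-6-phenylhexa-1,5-dien-1-yl]zinc | C[C@H](/C=C/c1ccccc1)C/C=C/[Zn]Cl | intermediate
24 | (3S,4S,6S)-3-{2-[(tert-butyldimethylsilyl)oxy]ethyl}-4,6-dimethyl-6-[(2R,3E,6S,7E)-2,6-dimethyl-8-phenylocta-3,7-dien-1-yl]-1,2-dioxane | C[C@H](/C=C/c1ccccc1)C/C=C/[C@H](C)C[C@@]1(C)C[C@H](C)[C@H](CCO[Si](C)(C)C(C)(C)C)OO1 | intermediate
25 | 2-[(3S,4S,6S)-4,6-dimethyl-6-[(2R,3E,6S,7E)-2,6-dimethyl-8-phenylocta-3,7-dien-1-yl]-1,2-dioxan-3-yl]ethanol | C[C@H](/C=C/c1ccccc1)C/C=C/[C@H](C)C[C@@]1(C)C[C@H](C)[C@H](CCO)OO1 | intermediate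
26 | 2-[(3S,4S,6S)-4,6-dimethyl-6-[(2R,3E,6S,7E)-2,6-dimethyl-8-phenylocta-3,7-dien-1-yl]-1,2-dioxan-3-yl]acetic acid | C[C@H](/C=C/c1ccccc1)C/C=C/[C@H](C)C[C@@]1(C)C[C@H](C)[C@H](CC(=O)O)OO1 | target

**Step count**
Total step count: 19. Longest linear sequence: 15 steps (steps 1–12, then 17–19); steps 13–16 make the enyne arm.

**Steps most likely to fail**

1. Step 17 (Proposed new method). The chiral ligand may fail to control the face at which the planar C2' radical is captured, an unactivated methyl/alkyl carbinyl centre, giving poor diastereofacial selectivity. Low-valent nickel may also reductively cleave the O–O bond. The fallback uses known, stereospecific chemistry; it sets out from 12 and comes back at 24. Alkene 12 would be hydroborated with Markovnikov and enantio-control (CuCl, bulky chiral bisphosphine, KOMe, B2pin2, MeOH, THF) to the secondary boronate (3S,4S,6S)-3-{2-[(tert-butyldimethylsilyl)oxy]ethyl}-4,6-dimethyl-6-[(2R)-2-(4,4,5,5-tetramethyl-1,3,2-dioxaborolan-2-yl)propyl]-1,2-dioxane F1. Enyne 21 would be converted by hydrozirconation and iodination (Cp2Zr(H)Cl, then I2) into [(1E,3S,5E)-6-iodo-3-methylhexa-1,5-dien-1-yl]benzene F2. Iodine–lithium exchange on F2 (t-BuLi, –78 °C) and addition of F1 would give the boronate complex. PhSeCl and then mCPBA would trigger 1,2-migration with retention at C2' and syn-elimination (Zweifel olefination, selenium variant), which should deliver 24 with the (E)-alkene.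

2. Step 10. Heterolysis of the O–O bond or fragmentation of the peroxycarbenium ion may outrun capture by the weakly nucleophilic allylsilane, or the facial selectivity of the attack may erode. The fallback sets out from 11 and comes back at 14. Mukaiyama-type addition of the far more nucleophilic 2-(trimethylsilyloxy)propene (TMSOTf, CH2Cl2, –78 °C) would give (3S,4S,6R)-3-{2-[(tert-butyldimethylsilyl)oxy]ethyl}-4,6-dimethyl-6-(2-oxopropyl)-1,2-dioxane F3. Reduction with NaBH4/CeCl3 (MeOH, –40 °C) would give 14, which also removes mercury from the route.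

3. Step 11. During reductive demercuration the primary carbon radical lies δ to O1 and may attack the O–O bond by intramolecular homolytic substitution. The alkaline borohydride medium may also start base-induced cleavage of the peroxide at C3–H. The fallback sets out from 12 and comes back at 15 without any new compound. It is a Markovnikov hydrobromination by cobalt-mediated hydrogen-atom transfer (Co(acac)2, t-BuOOH, Et3SiH, TsBr), which passes only through the C2' radical (γ to O1) and needs neither base nor phosphine.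

**Further compounds**
F1 | step 17 | (3S,4S,6S)-3-{2-[(tert-butyldimethylsilyl)oxy]ethyl}-4,6-dimethyl-6-[(2R)-2-(4,4,5,5-tetramethyl-1,3,2-dioxaborolan-2-yl)propyl]-1,2-dioxane | CC1(C)OB(OC1(C)C)[C@H](C)C[C@@]1(C)C[C@H](C)[C@H](CCO[Si](C)(C)C(C)(C)C)OO1
F2 | step 17 | [(1E,3S,5E)-6-iodo-3-methylhexa-1,5-dien-1-yl]benzene | C[C@H](/C=C/c1ccccc1)C/C=C/I
F3 | step 10 | (3S,4S,6R)-3-{2-[(tert-butyldimethylsilyl)oxy]ethyl}-4,6-dimethyl-6-(2-oxopropyl)-1,2-dioxane | CC(=O)C[C@@]1(C)C[C@H](C)[C@H](CCO[Si](C)(C)C(C)(C)C)OO1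
F0 | step 11 | none | none
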